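**Strategy.** The chroman is disconnected in its pyran ring between the gem-dimethyl carbon C2 and the C3 methylene. C2 is a tertiary carbon flanked by the ring oxygen O1, so it is an ideal nucleophilic radical, and C3–C4 is an ethylene bridge that can arrive as an aryl vinyl group. In one operation, visible-light decarboxylation of an open-chain 2-aryloxy-2-methylpropanoic acid bearing an ortho-vinyl group creates the C2 radical, closes the pyran ring 6-endo and caps C4 with hydrogen; the carboxyl group is a traceless activator and the product is the chroman aldehyde. A catalytic enantioselective Mukaiyama aldol addition then joins it to an (S)-dihydrobenzofuranyl methyl ketone made by Shi epoxidation and 5-exo epoxide opening.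

Key step: step 3

Remark: the (R,R)-form of the dimeric binaphthyldiamine phosphoramide/SiCl4 catalyst is taken to direct nucleophiles to the Re face of aromatic aldehydes, so the (S,S)-form is used for the Si-face attack that gives the (S)-carbinol; should the sense prove opposite, the antipodal catalyst is used.

**Step 1**
Reactants: 1 3-bromo-4-hydroxybenzaldehyde; 2 potassium vinyltrifluoroborate
Product: 3 4-hydroxy-3-vinylbenzaldehyde
Conditions: PdCl2(dppf) (3 mol %), Cs2CO3 (3 equiv), THF/H2O 9:1, 80 °C
Reagents that add atoms: none
Why: Suzuki–Miyaura vinylation, in which oxidative addition into the C–Br bond is helped by the para-formyl group, the free phenol is tolerated as its phenoxide and no stereocentre is formed.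

**Step 2**
Reactants: 3 4-hydroxy-3-vinylbenzaldehyde; 4 ethyl 2-bromo-2-methylpropanoate
Product: 6 2-(4-formyl-2-vinylphenoxy)-2-methylpropanoic acid, via ethyl ester 5 (not isolated)
Conditions: Cs2CO3, MeCN, 70 °C; then LiOH, THF/H2O, rt; HCl work-up
Reagents that add atoms: lithium hydroxide, [Li+].[OH-]
Why: Williamson ether synthesis of the fibrate type (phenoxide plus tertiary α-bromo ester) followed by saponification in the same flask, the aldehyde having no enolisable partner and the vinyl group being inert to both stages.

**Step 3**
Reactants: 6 2-(4-formyl-2-vinylphenoxy)-2-methylpropanoic acid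
Product: 7 2,2-dimethylchroman-6-carbaldehyde
Conditions: [Ir(dF(CF3)ppy)2(dtbbpy)]PF6 (1 mol %), 2,4,6-triisopropylbenzenethiol (5 mol %), Cs2CO3 (10 mol %), degassed DMF (0.01 M), blue LEDs (450 nm), rt
Reagents that add atoms: none
Why: Photoredox decarboxylative radical cyclisation (intramolecular Giese-type hydroalkylation): the carboxylate of 6 is oxidised by the excited iridium photocatalyst and loses CO2 to give the tertiary α-aryloxyalkyl radical at the future C2, which adds to the CH2 terminus of the ortho-vinyl group (future C3) to form the C2–C3 bond and a benzylic radical at C4; hydrogen-atom transfer from the arenethiol caps C4, and the thiyl radical is reduced by the reduced iridium complex and reprotonated by 6, so the acid proton ends on C4 and the cycle is redox-neutral. The closest known reaction type is the visible-light decarboxylative addition of α-oxy carboxylic acids to alkenes with thiol hydrogen-atom-transfer co-catalysis. The pyran ring closes in the 6-endo-trig mode. No stereocentre is formed. The step needs 6-endo over 5-exo closure and ring closure before hydrogen-atom transfer to the open-chain radical: the bulky tertiary radical attacks the unsubstituted styrene terminus to give a benzylic radical, whereas 5-exo attack at the aryl-substituted carbon would give an unstabilised primary radical, and low thiol loading at high dilution keeps the quench slower than cyclisation. The aldehyde is not attacked by the nucleophilic radical, and the stabilised arenethiyl radical does not abstract the formyl hydrogen.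

**Step 4**
Reactants: 8 1-(2,4-dihydroxyphenyl)ethanone; 9 2-methylbut-3-en-2-ol
Product: 10 1-[2,4-dihydroxy-5-(3-methylbut-2-en-1-yl)phenyl]ethanone
Conditions: BF3·OEt2 (0.3 equiv), dioxane, rt
Reagents that add atoms: none
Why: Friedel–Crafts prenylation through the dimethylallyl cation, in which C5 (para to the chelated 2-OH, ortho to the free 4-OH) is the unhindered activated position while C3 lies between two oxygens, and substoichiometric Lewis acid at partial conversion limits diprenylation and acid closure of the prenylphenol to a chroman.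

**Step 5**
Reactants: 10 1-[2,4-dihydroxy-5-(3-methylbut-2-en-1-yl)phenyl]ethanone
Product: 11 1-[4-(tert-butyldimethylsilyloxy)-2-hydroxy-5-(3-methylbut-2-en-1-yl)phenyl]ethanone
Conditions: TBSCl (1.05 equiv), imidazole, DMF, 0 °C
Reagents that add atoms: tert-butyldimethylsilyl chloride, CC(C)(C)[Si](C)(C)Cl
Why: Selective silylation, because the 2-OH is held in a hydrogen bond to the acetyl carbonyl and only the 4-OH reacts with one equivalent of TBSCl.

**Step 6**
Reactants: 11 1-[4-(tert-butyldimethylsilyloxy)-2-hydroxy-5-(3-methylbut-2-en-1-yl)phenyl]ethanone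
Product: 13 (S)-1-[6-hydroxy-2-(2-hydroxypropan-2-yl)-2,3-dihydrobenzofuran-5-yl]ethanone, via epoxide 12 (not isolated)
Conditions: 1,2:4,5-di-O-isopropylidene-β-D-erythro-hexo-2,3-diulo-2,6-pyranose (30 mol %), Oxone, K2CO3, Bu4NHSO4 (cat.), MeCN/CH2(OMe)2/aq. Na2B4O7–Na2EDTA buffer, 0 °C; then TBAF, THF, 0 °C to rt
Reagents that add atoms: Oxone (potassium peroxymonosulfate), [K+].[O-]S(=O)(=O)OO
Why: Shi asymmetric epoxidation followed by 5-exo-tet epoxide opening, in which the dioxirane of the D-fructose-derived ketone should epoxidise the trisubstituted alkene through the spiro transition state to the (R)-epoxide and fluoride then frees the 4-phenoxide, which opens the epoxide at the secondary carbon with inversion (basic medium, so no 6-endo opening at the tertiary carbon) and so sets the (S)-configured C2 of the dihydrobenzofuran.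

**Step 7**
Reactants: 13 (S)-1-[6-hydroxy-2-(2-hydroxypropan-2-yl)-2,3-dihydrobenzofuran-5-yl]ethanone
Product: 14 tris(trimethylsilyl) derivative of 13 (trimethylsilyl enol ether of the methyl ketone, aryl trimethylsilyl ether, tertiary trimethylsilyl ether; S)
Conditions: TMSOTf (3.5 equiv), Et3N, CH2Cl2, 0 °C; pentane trituration, used crude
Reagents that add atoms: trimethylsilyl trifluoromethanesulfonate, C[Si](C)(C)OS(=O)(=O)C(F)(F)F
Why: Soft enolisation and silylation with TMSOTf and Et3N, which gives the only possible silyl enol ether of the methyl ketone while capping the phenol and the tertiary alcohol, so that no OH group remains to consume SiCl4 in the next step and the stereocentre is not touched.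

**Step 8**
Reactants: 14 tris(trimethylsilyl) derivative of 13; 7 2,2-dimethylchroman-6-carbaldehyde
Product: 17 (S)-3-(2,2-dimethylchroman-6-yl)-3-hydroxy-1-[(S)-6-hydroxy-2-(2-hydroxypropan-2-yl)-2,3-dihydrobenzofuran-5-yl]propan-1-one (CNP0419761.2), via trichlorosilyl aldolate 15 (not isolated), via tertiary trimethylsilyl ether 16 (not isolated)
Conditions: SiCl4 (1.5 equiv), (S,S)-N,N'-bis(3,5-dimethyl-4-oxido-4,5-dihydro-3H-dinaphtho[2,1-d:1',2'-f][1,3,2]diazaphosphepin-4-yl)-N,N'-dimethylpentane-1,5-diamine (5 mol %), iPr2NEt (10 mol %), CH2Cl2, −78 °C; aq. KF/KH2PO4; then Et3N·3HF, THF, 0 °C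
Reagents that add atoms: none
Why: Lewis-base-activated SiCl4 Mukaiyama aldol addition, in which the chiral phosphoramide-bound trichlorosilyl cation binds aldehyde 7 and should let the enol ether attack only its Si face through an open transition state, setting the (S)-carbinol under catalyst control, while the buffered fluoride quench and Et3N·3HF remove all silyl groups under conditions too mild to dehydrate the aldol or to touch the remote (S)-centre.

**Compound list**

1 | 3-bromo-4-hydroxybenzaldehyde | O=Cc1ccc(O)c(Br)c1 | starting material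
2 | potassium vinyltrifluoroborate | C=C[B-](F)(F)F.[K+] | starting material
3 | 4-hydroxy-3-vinylbenzaldehyde | C=Cc1cc(C=O)ccc1O | intermediate
4 | ethyl 2-bromo-2-methylpropanoate | CCOC(=O)C(C)(C)Br | starting material
5 | ethyl 2-(4-formyl-2-vinylphenoxy)-2-methylpropanoate | CCOC(=O)C(C)(C)Oc1ccc(C=O)cc1C=C | intermediate
6 | 2-(4-formyl-2-vinylphenoxy)-2-methylpropanoic acid | OC(=O)C(C)(C)Oc1ccc(C=O)cc1C=C | intermediate
7 | 2,2-dimethylchroman-6-carbaldehyde | CC1(C)CCc2cc(C=O)ccc2O1 | intermediate
8 | 1-(2,4-dihydroxyphenyl)ethanone | CC(=O)c1ccc(O)cc1O | starting material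
9 | 2-methylbut-3-en-2-ol | CC(C)(O)C=C | starting material
10 | 1-[2,4-dihydroxy-5-(3-methylbut-2-en-1-yl)phenyl]ethanone | CC(=O)c1cc(CC=C(C)C)c(O)cc1O | intermediate
11 | 1-[4-(tert-butyldimethylsilyloxy)-2-hydroxy-5-(3-methylbut-2-en-1-yl)phenyl]ethanone | CC(=O)c1cc(CC=C(C)C)c(O[Si](C)(C)C(C)(C)C)cc1O | intermediate
12 | 1-[4-(tert-butyldimethylsilyloxy)-5-{[(2R)-3,3-dimethyloxiran-2-yl]methyl}-2-hydroxyphenyl]ethanone | CC(=O)c1cc(C[C@H]2OC2(C)C)c(O[Si](C)(C)C(C)(C)C)cc1O | intermediate
13 | (S)-1-[6-hydroxy-2-(2-hydroxypropan-2-yl)-2,3-dihydrobenzofuran-5-yl]ethanone | CC(=O)c1cc2c(cc1O)O[C@H](C(C)(C)O)C2 | intermediate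
14 | (S)-6-(trimethylsilyloxy)-5-[1-(trimethylsilyloxy)vinyl]-2-[2-(trimethylsilyloxy)propan-2-yl]-2,3-dihydrobenzofuran | C=C(O[Si](C)(C)C)c1cc2c(cc1O[Si](C)(C)C)O[C@H](C(C)(C)O[Si](C)(C)C)C2 | intermediate
15 | O-trichlorosilyl aldolate carrying the aryl and tertiary trimethylsilyl ethers (S,S) | CC1(C)CCc2cc([C@@H](O[Si](Cl)(Cl)Cl)CC(=O)c3cc4c(cc3O[Si](C)(C)C)O[C@H](C(C)(C)O[Si](C)(C)C)C4)ccc2O1 | intermediate
16 | tertiary trimethylsilyl ether of the target (S,S) | CC1(C)CCc2cc([C@@H](O)CC(=O)c3cc4c(cc3O)O[C@H](C(C)(C)O[Si](C)(C)C)C4)ccc2O1 | intermediate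
17 | (S)-3-(2,2-dimethylchroman-6-yl)-3-hydroxy-1-[(S)-6-hydroxy-2-(2-hydroxypropan-2-yl)-2,3-dihydrobenzofuran-5-yl]propan-1-one (CNP0419761.2) | CC1(C)CCc2cc([C@@H](O)CC(=O)c3cc4c(cc3O)O[C@H](C(C)(C)O)C4)ccc2O1 | target

**Count.** Total steps: 8. Longest linear sequence: 5 steps (steps 4, 5, 6, 7 and 8, from compound 8).

**Steps most likely to fail**

Step 3. The open-chain tertiary radical may take a hydrogen atom before it cyclises (plain hydrodecarboxylation), the carboxylate may be oxidised inefficiently, or closure may go partly in the 5-exo mode. The fallback sets out from 6 and keeps the same ring closure but generates the radical reductively. Compound 6 is esterified with N-hydroxyphthalimide (N,N'-diisopropylcarbodiimide, cat. DMAP, CH2Cl2) to the redox-active ester 1,3-dioxoisoindolin-2-yl 2-(4-formyl-2-vinylphenoxy)-2-methylpropanoate F1. Irradiation of F1 with [Ru(bpy)3]Cl2, Hantzsch ester (diethyl 2,6-dimethyl-1,4-dihydropyridine-3,5-dicarboxylate) and iPr2NEt in CH2Cl2 under blue light should give the C2 radical by reductive fragmentation, independent of the oxidation potential of the substrate. The only hydrogen donor is then the Hantzsch ester, a much slower donor than a thiol, which leaves more time for the 6-endo closure. The fallback comes back to the route at 7.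

Step 8. Facial discrimination at the aldehyde may be poor or reversed with the hindered ortho-silyloxy aryl enol ether, or the aldol may dehydrate to the chalcone during desilylation. The fallback sets out from 13 and 7 and replaces the aldol addition by condensation and formal asymmetric hydration. Claisen–Schmidt condensation (KOH, EtOH, rt) should give the (E)-2'-hydroxychalcone F2. Copper-catalysed enantioselective conjugate borylation (CuCl, NaOtBu, 1-[2-(diphenylphosphino)ferrocenyl]ethyldicyclohexylphosphine (Josiphos) in the enantiomeric form that gives the (S)-boronate, B2pin2, MeOH, THF) should give the (S)-β-pinacolboryl ketone F3. Oxidation of the C–B bond with retention (NaBO3·4H2O, THF/H2O, rt) comes back to the route at 17.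

Step 4. Regiocontrol in the electrophilic prenylation may be lost (attack at C3, double prenylation, acid closure of the prenylphenol to a chroman). The fallback sets out from 8 and fixes the position by halogenation and cross-coupling. Bromination with NBS in MeCN at 0 °C, which should go para to the chelated 2-OH, gives 1-(5-bromo-2,4-dihydroxyphenyl)ethanone F4. Stille coupling of F4 with tributyl(3-methylbut-2-en-1-yl)stannane (Pd(PPh3)4, LiCl, DMF, 90 °C) places the prenyl group at C5 and comes back to the route at 10.

**Further compounds**

F1 | step 3 | 1,3-dioxoisoindolin-2-yl 2-(4-formyl-2-vinylphenoxy)-2-methylpropanoate | C=Cc1cc(C=O)ccc1OC(C)(C)C(=O)ON1C(=O)c2ccccc2C1=O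
F2 | step 8 | (E)-3-(2,2-dimethylchroman-6-yl)-1-[(S)-6-hydroxy-2-(2-hydroxypropan-2-yl)-2,3-dihydrobenzofuran-5-yl]prop-2-en-1-one | CC1(C)CCc2cc(/C=C/C(=O)c3cc4c(cc3O)O[C@H](C(C)(C)O)C4)ccc2O1
F3 | step 8 | (S)-3-(2,2-dimethylchroman-6-yl)-1-[(S)-6-hydroxy-2-(2-hydroxypropan-2-yl)-2,3-dihydrobenzofuran-5-yl]-3-(4,4,5,5-tetramethyl-1,3,2-dioxaborolan-2-yl)propan-1-one | CC1(C)CCc2cc([C@@H](B3OC(C)(C)C(C)(C)O3)CC(=O)c3cc4c(cc3O)O[C@H](C(C)(C)O)C4)ccc2O1
F4 | step 4 | 1-(5-bromo-2,4-dihydroxyphenyl)ethanone | CC(=O)c1cc(Br)c(O)cc1O
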